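**Plan** (icetexane numbering: ring A = C1–C5 and C10; seven-membered ring B = C5, C6, C7, C8, C9, C20, C10; ring C = C8, C9, C11–C14; C19 = lactone carbonyl on C4, bound through oxygen to C6)
- Retrosynthesis: the hydroxyquinone goes back to an 11,12,14-trimethoxyarene, the C6=C7 enol lactone and the C1 carbinol to a saturated 19,6-lactone and a C1 enone, and the lactone to a C19 aldehyde plus a C6 silyl ether.
- Ring A is then cut at C2–C3 and C4–C5: its C1 oxygen stands para to quaternary C4, which carries CH3 and C19, the pattern left by a 2-silyloxydiene (C5=C10–C1(OSi)=C2) adding to methacrolein.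
- Ring B is cut at C5=C10 (olefination), at C10–C20 (alkylation) and at the two aryl–CH2 bonds C7–C8 and C9–C20.
- Forward order: ring C (1,2,4-trimethoxybenzene) → C8 and C9 side chains → ring B by intramolecular Horner–Wadsworth–Emmons reaction → ring A by Diels–Alder reaction → lactone ring → C6–C7 dehydrogenation, C1 reduction, quinone.
- Stereochemistry: C6 comes from (S)-benzyl glycidyl ether and steers the diene face (C5), endo addition fixes C4, a Luche reduction sets C1, and C6 is erased afterwards.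

Key step: step 13

Assumption: ring bromination of 4 is taken to follow the pattern of 1,2,4-trimethoxybenzene itself and to enter para to the central methoxy group (the later C8); the later C9 is then the only ring position left for step 6.

Step 1
Reactants: 1 1,2,4-trimethoxybenzene
Product: 3 2-(2,3,6-trimethoxyphenyl)propan-2-ol, via aryllithium 2 (not isolated)
Conditions: n-BuLi, THF, 0 °C to rt; then acetone, −78 °C to rt
Reagents that add atoms: acetone CC(C)=O
Why: Directed ortho-lithiation at the ring position flanked by two methoxy groups (the later C13) followed by 1,2-addition to acetone should install the three isopropyl carbons.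

Step 2
Reactants: 3 2-(2,3,6-trimethoxyphenyl)propan-2-ol
Product: 4 2-isopropyl-1,3,4-trimethoxybenzene
Conditions: Et3SiH, CF3CO2H, CH2Cl2, 0 °C to rt
Reagents that add atoms: none
Why: Ionic hydrogenation: the tertiary benzylic cation of the electron-rich arene is captured by the silane hydride.

Step 3
Reactants: 4 2-isopropyl-1,3,4-trimethoxybenzene
Product: 5 1-bromo-3-isopropyl-2,4,5-trimethoxybenzene
Conditions: NBS, MeCN, 0 °C to rt
Reagents that add atoms: N-bromosuccinimide O=C1CCC(=O)N1Br
Why: Electrophilic aromatic bromination should enter at the later C8, which is ortho to the C14 methoxy group and para to the C12 methoxy group, whereas the other free position has only one ortho methoxy group.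

Step 4
Reactants: 5 1-bromo-3-isopropyl-2,4,5-trimethoxybenzene; 6 (S)-benzyl glycidyl ether
Product: 8 (S)-1-(benzyloxy)-3-(3-isopropyl-2,4,5-trimethoxyphenyl)propan-2-ol, via arylmagnesium bromide 7 (not isolated)
Conditions: Mg, THF, reflux; then CuI (10 mol %), 6, −30 °C to 0 °C
Reagents that add atoms: none
Why: Copper-catalysed Grignard opening of the terminal epoxide at its CH2 carbon (SN2) forms C7–C8 and carries the C6 stereocentre of 6 over unchanged.

Step 5
Reactants: 8 (S)-1-(benzyloxy)-3-(3-isopropyl-2,4,5-trimethoxyphenyl)propan-2-ol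
Product: 9 (S)-{[1-(benzyloxy)-3-(3-isopropyl-2,4,5-trimethoxyphenyl)propan-2-yl]oxy}(tert-butyl)dimethylsilane
Conditions: TBSCl, imidazole, DMF, rt
Reagents that add atoms: tert-butyldimethylsilyl chloride CC(C)(C)[Si](C)(C)Cl
Why: Standard silylation of the secondary alcohol gives the bulky C6 silyl ether that later steers the cycloaddition.

Step 6
Reactants: 9 (S)-{[1-(benzyloxy)-3-(3-isopropyl-2,4,5-trimethoxyphenyl)propan-2-yl]oxy}(tert-butyl)dimethylsilane
Product: 10 (S)-{[1-(benzyloxy)-3-(6-bromo-3-isopropyl-2,4,5-trimethoxyphenyl)propan-2-yl]oxy}(tert-butyl)dimethylsilane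
Conditions: NBS, MeCN, 0 °C to rt, dark
Reagents that add atoms: N-bromosuccinimide O=C1CCC(=O)N1Br
Why: Electrophilic aromatic bromination of the single remaining ring C–H (the later C9, ortho to the C11 methoxy group) is regiochemically unambiguous and leaves the silyl and benzyl ethers untouched.

Step 7
Reactants: 10 (S)-{[1-(benzyloxy)-3-(6-bromo-3-isopropyl-2,4,5-trimethoxyphenyl)propan-2-yl]oxy}(tert-butyl)dimethylsilane
Product: 12 {2-[(2S)-3-(benzyloxy)-2-(tert-butyldimethylsilyloxy)propyl]-4-isopropyl-3,5,6-trimethoxyphenyl}methanol, via arylmagnesium bromide 11 (not isolated)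
Conditions: Mg, THF, reflux; then (CH2O)n, 0 °C to rt
Reagents that add atoms: formaldehyde (as paraformaldehyde) C=O
Why: Grignard formation and hydroxymethylation with formaldehyde introduce C20 on C9 under conditions that do not disturb the silyl ether.

Step 8
Reactants: 12 {2-[(2S)-3-(benzyloxy)-2-(tert-butyldimethylsilyloxy)propyl]-4-isopropyl-3,5,6-trimethoxyphenyl}methanol
Product: 13 (S)-2-[3-(benzyloxy)-2-(tert-butyldimethylsilyloxy)propyl]-4-isopropyl-3,5,6-trimethoxybenzyl bromide
Conditions: CBr4, PPh3, CH2Cl2, 0 °C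
Reagents that add atoms: carbon tetrabromide BrC(Br)(Br)Br
Why: The Appel reaction converts the primary benzylic alcohol into the bromide under neutral conditions that the silyl ether tolerates.

Step 9
Reactants: 13 (S)-2-[3-(benzyloxy)-2-(tert-butyldimethylsilyloxy)propyl]-4-isopropyl-3,5,6-trimethoxybenzyl bromide; 14 diethyl (2-oxopropyl)phosphonate
Product: 16 diethyl (1-{2-[(2S)-3-(benzyloxy)-2-(tert-butyldimethylsilyloxy)propyl]-4-isopropyl-3,5,6-trimethoxyphenyl}-3-oxobutan-2-yl)phosphonate (both epimers at the phosphonate carbon), via sodium enolate 15 (not isolated)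
Conditions: NaH, THF, 0 °C; then 13, 0 °C to rt
Reagents that add atoms: none
Why: SN2 C-alkylation of the stabilised β-ketophosphonate anion by the reactive benzylic bromide forms C20–C10; the new centre at C10 is of no consequence because it becomes sp2 in step 11.

Step 10
Reactants: 16 diethyl (1-{2-[(2S)-3-(benzyloxy)-2-(tert-butyldimethylsilyloxy)propyl]-4-isopropyl-3,5,6-trimethoxyphenyl}-3-oxobutan-2-yl)phosphonate
Product: 17 diethyl (1-{2-[(2S)-2-(tert-butyldimethylsilyloxy)-3-hydroxypropyl]-4-isopropyl-3,5,6-trimethoxyphenyl}-3-oxobutan-2-yl)phosphonate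
Conditions: H2 (1 atm), Pd/C, EtOAc, rt
Reagents that add atoms: none
Why: Hydrogenolysis removes the benzyl ether while ketone, phosphonate, silyl ether and the fully substituted arene stay intact.

Step 11
Reactants: 17 diethyl (1-{2-[(2S)-2-(tert-butyldimethylsilyloxy)-3-hydroxypropyl]-4-isopropyl-3,5,6-trimethoxyphenyl}-3-oxobutan-2-yl)phosphonate
Product: 19 1-[(8S)-8-(tert-butyldimethylsilyloxy)-2-isopropyl-1,3,4-trimethoxy-8,9-dihydro-5H-benzo[7]annulen-6-yl]ethan-1-one, via silyloxy aldehyde 18 (not isolated)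
Conditions: Dess–Martin periodinane, CH2Cl2, rt; then Ba(OH)2, THF/H2O (40:1), rt, high dilution
Reagents that add atoms: none
Why: Dess–Martin oxidation followed by an intramolecular Horner–Wadsworth–Emmons olefination closes ring B at C5=C10; the mild barium base should not epimerise the α-silyloxy aldehyde, and the ring allows only one alkene geometry.

Step 12
Reactants: 19 1-[(8S)-8-(tert-butyldimethylsilyloxy)-2-isopropyl-1,3,4-trimethoxy-8,9-dihydro-5H-benzo[7]annulen-6-yl]ethan-1-one
Product: 20 (8S)-8-(tert-butyldimethylsilyloxy)-6-[1-(tert-butyldimethylsilyloxy)ethenyl]-2-isopropyl-1,3,4-trimethoxy-8,9-dihydro-5H-benzo[7]annulene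
Conditions: TBSOTf, Et3N, CH2Cl2, −78 °C to 0 °C
Reagents that add atoms: tert-butyldimethylsilyl trifluoromethanesulfonate CC(C)(C)[Si](C)(C)OS(=O)(=O)C(F)(F)F
Why: Soft enolisation of the methyl ketone at its methyl group with O-silylation gives the cross-conjugated 2-silyloxydiene C5=C10–C1(OSi)=C2, as is usual for acetyl cycloalkenes.

Step 13
Reactants: 20 (8S)-8-(tert-butyldimethylsilyloxy)-6-[1-(tert-butyldimethylsilyloxy)ethenyl]-2-isopropyl-1,3,4-trimethoxy-8,9-dihydro-5H-benzo[7]annulene; 21 methacrolein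
Product: 22 (4S,5R,6S)-1,6-bis(tert-butyldimethylsilyloxy)-11,12,14-trimethoxyicetexa-1(10),8,11,13-tetraen-19-al
Conditions: Me2AlCl (1.5 equiv), 21 (4 equiv), CH2Cl2, −78 °C to −40 °C
Reagents that add atoms: none
Why: Aluminium bound to the formyl oxygen lowers the LUMO of 21, and the nucleophilic CH2 terminus C2 of the diene bonds to the β-carbon C3 ahead of the C5–C4 bond in an asynchronous [4+2] transition state (a Michael addition followed by ring closure would give the same adduct). The closest known reaction type is the Lewis acid-promoted Diels–Alder reaction of 2-silyloxy-1,3-dienes with α-substituted acroleins, which makes formyl-bearing quaternary carbons. Ring A (C1, C2, C3, C4, C5, C10) closes by intermolecular cycloaddition onto the preformed ring B, whose C5=C10 bond is one half of the diene. C5 should be set by approach to the diene face opposite the C7 arm and the arene of the puckered ring B, with the C6 silyloxy group pseudo-equatorial, so that the C6 centre from 6 fixes the absolute configuration; C4 should be set relative to C5 by endo orientation of the aluminium-bound formyl group, which puts C19 cis to C6 and the methyl group exo. Regiochemistry (C1 oxygen para to C4) follows from the large HOMO coefficient at C2 and the large LUMO coefficient at the β-carbon of the enal. The step needs endo and facial selectivity and cycloaddition in preference to aldol addition, which low temperature, the bulky TBS enol ether and the C6 substituent should secure.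

Step 14
Reactants: 22 (4S,5R,6S)-1,6-bis(tert-butyldimethylsilyloxy)-11,12,14-trimethoxyicetexa-1(10),8,11,13-tetraen-19-al
Product: 23 (4S,5S,6S)-6-(tert-butyldimethylsilyloxy)-11,12,14-trimethoxy-1-oxoicetexa-8,10(20),11,13-tetraen-19-al (same geometry as 22; the C5 descriptor changes by priority only)
Conditions: Pd(OAc)2 (1.1 equiv), MeCN/DMSO, 40 °C
Reagents that add atoms: none
Why: Saegusa oxidation: the palladium enolate at C10 should lose the benzylic C20 hydride to give the aryl-conjugated enone, since elimination toward C5 would create a tetrasubstituted alkene next to quaternary C4.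

Step 15
Reactants: 23 (4S,5S,6S)-6-(tert-butyldimethylsilyloxy)-11,12,14-trimethoxy-1-oxoicetexa-8,10(20),11,13-tetraen-19-al
Product: 24 (4S,5R,6S)-6-(tert-butyldimethylsilyloxy)-11,12,14-trimethoxy-1-oxoicetexa-8,10(20),11,13-tetraen-19-oic acid
Conditions: NaClO2, NaH2PO4, 2-methyl-2-butene, t-BuOH/H2O, 0 °C to rt
Reagents that add atoms: sodium chlorite [Na+].[O-]Cl=O
Why: Pinnick oxidation of the neopentyl aldehyde is safe here because C4 is quaternary and the arene has no free position for chlorination.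

Step 16
Reactants: 24 (4S,5R,6S)-6-(tert-butyldimethylsilyloxy)-11,12,14-trimethoxy-1-oxoicetexa-8,10(20),11,13-tetraen-19-oic acid
Product: 26 (4S,5R,6S)-11,12,14-trimethoxy-1-oxoicetexa-8,10(20),11,13-tetraen-19,6-olide, via hydroxy acid 25 (not isolated)
Conditions: HF·pyridine, THF, 0 °C to rt; then DCC, DMAP (cat.), CH2Cl2, rt
Reagents that add atoms: none
Why: Desilylation followed by Steglich lactonisation of the γ-hydroxy acid closes the five-membered lactone with retention at C6, which is possible because the endo cycloaddition placed C19 and C6 cis on ring A.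

Step 17
Reactants: 26 (4S,5R,6S)-11,12,14-trimethoxy-1-oxoicetexa-8,10(20),11,13-tetraen-19,6-olide
Product: 27 (4S,5R)-11,12,14-trimethoxy-1-oxoicetexa-6,8,10(20),11,13-pentaen-19,6-olide
Conditions: DDQ, 1,4-dioxane, 60 °C
Reagents that add atoms: none
Why: DDQ dehydrogenation: hydride abstraction from benzylic C7 (cation stabilised by the ortho and para methoxy groups) and loss of the C6 proton should give the aryl-conjugated enol lactone and remove the C6 stereocentre.

Step 18
Reactants: 27 (4S,5R)-11,12,14-trimethoxy-1-oxoicetexa-6,8,10(20),11,13-pentaen-19,6-olide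
Product: 28 (1R,4S,5R)-1-hydroxy-11,12,14-trimethoxyicetexa-6,8,10(20),11,13-pentaen-19,6-olide
Conditions: NaBH4, CeCl3·7H2O, MeOH, −78 °C
Reagents that add atoms: none
Why: Luche 1,2-reduction: axial hydride delivery from the convex face that carries the C4 methyl group and the C5 hydrogen, away from the cis-fused lactone, should give the equatorial C1 alcohol cis to C19.

Step 19
Reactants: 28 (1R,4S,5R)-1-hydroxy-11,12,14-trimethoxyicetexa-6,8,10(20),11,13-pentaen-19,6-olide
Product: 29 (1R,4S,5R)-1-hydroxy-12-methoxy-11,14-dioxoicetexa-6,8,10(20),12-tetraen-19,6-olide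
Conditions: (NH4)2Ce(NO3)6, MeCN/H2O (2:1), 0 °C
Reagents that add atoms: water O
Why: Oxidative demethylation of the para-related C11 and C14 methoxy groups by tetravalent cerium gives the 2-methoxy-1,4-benzoquinone, a fast reaction that allylic alcohols and lactones normally survive.

Step 20
Reactants: 29 (1R,4S,5R)-1-hydroxy-12-methoxy-11,14-dioxoicetexa-6,8,10(20),12-tetraen-19,6-olide
Product: 30 target
Conditions: HClO4 (aq., cat.), 1,4-dioxane, rt
Reagents that add atoms: water O
Why: Acid-catalysed addition–elimination hydrolysis of the vinylogous methyl ester (2-methoxyquinone) frees the C12 hydroxyl; the C1 alcohol should resist ionisation because its allyl system is conjugated to the electron-poor quinone.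

**Compound list**
1 | 1,2,4-trimethoxybenzene | COc1ccc(OC)c(OC)c1 | starting material
2 | 3-lithio-1,2,4-trimethoxybenzene | [Li]c1c(OC)ccc(OC)c1OC | intermediate
3 | 2-(2,3,6-trimethoxyphenyl)propan-2-ol | CC(C)(O)c1c(OC)ccc(OC)c1OC | intermediate
4 | 2-isopropyl-1,3,4-trimethoxybenzene | CC(C)c1c(OC)ccc(OC)c1OC | intermediate
5 | 1-bromo-3-isopropyl-2,4,5-trimethoxybenzene | COc1cc(Br)c(OC)c(C(C)C)c1OC | intermediate
6 | (S)-benzyl glycidyl ether, (S)-2-[(benzyloxy)methyl]oxirane | C(OCc1ccccc1)[C@@H]1CO1 | starting material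
7 | (3-isopropyl-2,4,5-trimethoxyphenyl)magnesium bromide | COc1cc([Mg]Br)c(OC)c(C(C)C)c1OC | intermediate
8 | (S)-1-(benzyloxy)-3-(3-isopropyl-2,4,5-trimethoxyphenyl)propan-2-ol | COc1c(C(C)C)c(OC)c(OC)cc1C[C@H](O)COCc2ccccc2 | intermediate
9 | (S)-{[1-(benzyloxy)-3-(3-isopropyl-2,4,5-trimethoxyphenyl)propan-2-yl]oxy}(tert-butyl)dimethylsilane | COc1c(C(C)C)c(OC)c(OC)cc1C[C@H](O[Si](C)(C)C(C)(C)C)COCc2ccccc2 | intermediate
10 | (S)-{[1-(benzyloxy)-3-(6-bromo-3-isopropyl-2,4,5-trimethoxyphenyl)propan-2-yl]oxy}(tert-butyl)dimethylsilane | COc1c(C(C)C)c(OC)c(OC)c(Br)c1C[C@H](O[Si](C)(C)C(C)(C)C)COCc2ccccc2 | intermediate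
11 | arylmagnesium bromide from 10 (MgBr in place of Br at the later C9) | COc1c(C(C)C)c(OC)c(OC)c([Mg]Br)c1C[C@H](O[Si](C)(C)C(C)(C)C)COCc2ccccc2 | intermediate
12 | {2-[(2S)-3-(benzyloxy)-2-(tert-butyldimethylsilyloxy)propyl]-4-isopropyl-3,5,6-trimethoxyphenyl}methanol | COc1c(C(C)C)c(OC)c(OC)c(CO)c1C[C@H](O[Si](C)(C)C(C)(C)C)COCc2ccccc2 | intermediate
13 | (S)-2-[3-(benzyloxy)-2-(tert-butyldimethylsilyloxy)propyl]-4-isopropyl-3,5,6-trimethoxybenzyl bromide | COc1c(C(C)C)c(OC)c(OC)c(CBr)c1C[C@H](O[Si](C)(C)C(C)(C)C)COCc2ccccc2 | intermediate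
14 | diethyl (2-oxopropyl)phosphonate | CCOP(=O)(CC(C)=O)OCC | starting material
15 | sodium enolate of diethyl (2-oxopropyl)phosphonate | CCOP(=O)(OCC)C=C(C)[O-].[Na+] | intermediate
16 | diethyl (1-{2-[(2S)-3-(benzyloxy)-2-(tert-butyldimethylsilyloxy)propyl]-4-isopropyl-3,5,6-trimethoxyphenyl}-3-oxobutan-2-yl)phosphonate, both epimers at the phosphonate carbon | COc1c(C(C)C)c(OC)c(OC)c(CC(C(C)=O)P(=O)(OCC)OCC)c1C[C@H](O[Si](C)(C)C(C)(C)C)COCc2ccccc2 | intermediate
17 | diethyl (1-{2-[(2S)-2-(tert-butyldimethylsilyloxy)-3-hydroxypropyl]-4-isopropyl-3,5,6-trimethoxyphenyl}-3-oxobutan-2-yl)phosphonate | COc1c(C(C)C)c(OC)c(OC)c(CC(C(C)=O)P(=O)(OCC)OCC)c1C[C@H](O[Si](C)(C)C(C)(C)C)CO | intermediate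
18 | diethyl (1-{2-[(2S)-2-(tert-butyldimethylsilyloxy)-3-oxopropyl]-4-isopropyl-3,5,6-trimethoxyphenyl}-3-oxobutan-2-yl)phosphonate | COc1c(C(C)C)c(OC)c(OC)c(CC(C(C)=O)P(=O)(OCC)OCC)c1C[C@H](O[Si](C)(C)C(C)(C)C)C=O | intermediate
19 | 1-[(8S)-8-(tert-butyldimethylsilyloxy)-2-isopropyl-1,3,4-trimethoxy-8,9-dihydro-5H-benzo[7]annulen-6-yl]ethan-1-one (ring B enone: C5=C10, acetyl on C10, silyl ether on C6) | COc1c(C(C)C)c(OC)c(OC)c2c1C[C@H](O[Si](C)(C)C(C)(C)C)C=C(C(C)=O)C2 | intermediate
20 | (8S)-8-(tert-butyldimethylsilyloxy)-6-[1-(tert-butyldimethylsilyloxy)ethenyl]-2-isopropyl-1,3,4-trimethoxy-8,9-dihydro-5H-benzo[7]annulene (2-silyloxydiene C5=C10–C1(OSi)=C2) | COc1c(C(C)C)c(OC)c(OC)c2c1C[C@H](O[Si](C)(C)C(C)(C)C)C=C(C(=C)O[Si](C)(C)C(C)(C)C)C2 | intermediate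
21 | methacrolein (2-methylprop-2-enal) | CC(=C)C=O | starting material
22 | (4S,5R,6S)-1,6-bis(tert-butyldimethylsilyloxy)-11,12,14-trimethoxyicetexa-1(10),8,11,13-tetraen-19-al (C19 formyl cis to C6 on ring A, C4 methyl cis to H5) | COc1c(C(C)C)c(OC)c(OC)c2c1C[C@H](O[Si](C)(C)C(C)(C)C)[C@@H]3C(C2)=C(O[Si](C)(C)C(C)(C)C)CC[C@]3(C)C=O | intermediate
23 | (4S,5S,6S)-6-(tert-butyldimethylsilyloxy)-11,12,14-trimethoxy-1-oxoicetexa-8,10(20),11,13-tetraen-19-al | COc1c(C(C)C)c(OC)c(OC)c2c1C[C@H](O[Si](C)(C)C(C)(C)C)[C@@H]3C(=C2)C(=O)CC[C@]3(C)C=O | intermediate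
24 | (4S,5R,6S)-6-(tert-butyldimethylsilyloxy)-11,12,14-trimethoxy-1-oxoicetexa-8,10(20),11,13-tetraen-19-oic acid | COc1c(C(C)C)c(OC)c(OC)c2c1C[C@H](O[Si](C)(C)C(C)(C)C)[C@@H]3C(=C2)C(=O)CC[C@]3(C)C(=O)O | intermediate
25 | (4S,5R,6S)-6-hydroxy-11,12,14-trimethoxy-1-oxoicetexa-8,10(20),11,13-tetraen-19-oic acid | COc1c(C(C)C)c(OC)c(OC)c2c1C[C@H](O)[C@@H]3C(=C2)C(=O)CC[C@]3(C)C(=O)O | intermediate
26 | (4S,5R,6S)-11,12,14-trimethoxy-1-oxoicetexa-8,10(20),11,13-tetraen-19,6-olide (H5 and H6 trans) | COc1c(C(C)C)c(OC)c(OC)c2c1C[C@@H]3OC(=O)[C@@]4(C)CCC(=O)C(=C2)[C@@H]34 | intermediate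
27 | (4S,5R)-11,12,14-trimethoxy-1-oxoicetexa-6,8,10(20),11,13-pentaen-19,6-olide | COc1c(C(C)C)c(OC)c(OC)c2c1C=C3OC(=O)[C@@]4(C)CCC(=O)C(=C2)[C@@H]34 | intermediate
28 | (1R,4S,5R)-1-hydroxy-11,12,14-trimethoxyicetexa-6,8,10(20),11,13-pentaen-19,6-olide | COc1c(C(C)C)c(OC)c(OC)c2c1C=C3OC(=O)[C@@]4(C)CC[C@@H](O)C(=C2)[C@@H]34 | intermediate
29 | (1R,4S,5R)-1-hydroxy-12-methoxy-11,14-dioxoicetexa-6,8,10(20),12-tetraen-19,6-olide (12-O-methyl ether of the target) | CC(C)C1=C(OC)C(=O)C2=C(C=C3OC(=O)[C@@]4(C)CC[C@@H](O)C(=C2)[C@@H]34)C1=O | intermediate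
30 | (1R,4S,5R)-1,12-dihydroxy-11,14-dioxoicetexa-6,8,10(20),12-tetraen-19,6-olide | CC(C)C1=C(O)C(=O)C2=C(C=C3OC(=O)[C@@]4(C)CC[C@@H](O)C(=C2)[C@@H]34)C1=O | target

**Step count and risks**
Total: 20 steps. Longest linear sequence: 20 steps (1 to 30); 6, 14 and 21 enter as purchased fragments.

Steps most likely to fail:

1. Step 13. The bimolecular cycloaddition may lose facial or endo control, or the silyl enol ether may attack the aluminium-bound aldehyde in an aldol sense. The fallback tethers the dienophile and forms the same C2–C3 and C4–C5 bonds. Setting out from 19, HF·pyridine frees the C6 alcohol F1. A Mitsunobu esterification with methacrylic acid (PPh3, DIAD) inverts C6 and gives the methacrylate F2. TBSOTf/Et3N then gives the silyloxydiene ester F3. Heating in toluene (BHT, 110–140 °C) should bring about an intramolecular Diels–Alder reaction. The three-atom C6–O–C19 tether delivers the dienophile to the diene face anti to C7, which is why C6 is inverted first, and ring A and the lactone close together to give the silyl enol ether lactone F4. The cis ring fusion at C4–C5 requires the ester carbonyl to lie under the diene. Saegusa oxidation with Pd(OAc)2 gives the lactone enone F5, the C6 epimer of 26. The DDQ dehydrogenation of step 17 removes that centre, and the route is rejoined at 27.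

2. Step 14. β-Hydride elimination may go toward C5 instead of C20, or the hindered TBS enol ether may react so slowly that it is hydrolysed to the saturated ketone. The fallback replaces the organopalladium pathway by hydride abstraction: 22 is treated with DDQ and 2,6-lutidine in CH2Cl2 at 0 °C. Abstraction of the benzylic C20 hydride gives a siloxy-stabilised allyl cation that loses the silyl group, so cation stability fixes the position of the double bond. This leads from 22 directly to 23 and passes through no new compound (F0).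

3. Step 17. The benzylic cation may be trapped by the reduced quinone or by water, the trimethoxyarene may be over-oxidised, or the strained lactone of step 16 may close reluctantly and starve the step. The fallback sets out from 24: desilylation (HF·pyridine) and Dess–Martin oxidation of the C6 alcohol give the γ-keto acid F6. Enol lactonisation (Ac2O, NaOAc, 80 °C) with enolisation toward the benzylic C7 then gives the enol lactone 27 directly.

**Further compounds**
F1 | step 13 | 1-[(8S)-8-hydroxy-2-isopropyl-1,3,4-trimethoxy-8,9-dihydro-5H-benzo[7]annulen-6-yl]ethan-1-one | COc1c(C(C)C)c(OC)c(OC)c2c1C[C@H](O)C=C(C(C)=O)C2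
F2 | step 13 | (8R)-6-acetyl-2-isopropyl-1,3,4-trimethoxy-8,9-dihydro-5H-benzo[7]annulen-8-yl 2-methylprop-2-enoate | COc1c(C(C)C)c(OC)c(OC)c2c1C[C@@H](OC(=O)C(C)=C)C=C(C(C)=O)C2
F3 | step 13 | (8R)-6-[1-(tert-butyldimethylsilyloxy)ethenyl]-2-isopropyl-1,3,4-trimethoxy-8,9-dihydro-5H-benzo[7]annulen-8-yl 2-methylprop-2-enoate | COc1c(C(C)C)c(OC)c(OC)c2c1C[C@@H](OC(=O)C(C)=C)C=C(C(=C)O[Si](C)(C)C(C)(C)C)C2
F4 | step 13 | (4S,5R,6R)-1-(tert-butyldimethylsilyloxy)-11,12,14-trimethoxyicetexa-1(10),8,11,13-tetraen-19,6-olide | COc1c(C(C)C)c(OC)c(OC)c2c1C[C@H]3OC(=O)[C@@]4(C)CCC(O[Si](C)(C)C(C)(C)C)=C(C2)[C@@H]34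
F5 | step 13 | (4S,5R,6R)-11,12,14-trimethoxy-1-oxoicetexa-8,10(20),11,13-tetraen-19,6-olide | COc1c(C(C)C)c(OC)c(OC)c2c1C[C@H]3OC(=O)[C@@]4(C)CCC(=O)C(=C2)[C@@H]34
F0 | step 14 | none | none
F6 | step 17 | (4S,5R)-11,12,14-trimethoxy-1,6-dioxoicetexa-8,10(20),11,13-tetraen-19-oic acid | COc1c(C(C)C)c(OC)c(OC)c2c1CC(=O)[C@@H]3C(=C2)C(=O)CC[C@]3(C)C(=O)O
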